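**Retrosynthetic overview**

1. Ring key (isoflavone numbering): A = phloroglucinol-derived benzene ring, C = γ-pyranone, B = hydroxyquinol-derived benzene ring, D = furan, E = dimethyldihydropyran on ring A, F = dimethyl-2H-pyran on ring B.
2. Key disconnection: the C-3–C-1′ bond, ring C and ring D are cut together, back to an ortho-hydroxyaryl enaminone (rings A/E) and a pyranobenzoquinone (rings B/F). In the forward sense the 2′,5′-dihydroxyisoflavone formed in the flask is oxidised to its quinone and O-2′ closes onto C-2, the chemical counterpart of the plant's 2′-hydroxyisoflavone → coumaronochromone oxidative cyclisation.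
3. Ring F: oxa-6π electrocyclisation of the oxatriene from oxidised hydroxyquinol and prenal, the same closure an oxidised ortho-prenyl phenol undergoes.
4. Ring E: acid-mediated C-prenylation of phloroacetophenone with isoprene and cyclisation of the prenyl group onto the para hydroxyl.
5. Order of ring formation: E and F first (separate fragments), then C, then D. One MOM group on the future 5-OH decides which ortho hydroxyl closes ring C (angular fusion).

Assumption: the target SMILES has no stereocentre, so the target is one achiral compound and the route needs no stereocontrol.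

**Route**

Step 1
Reactants: 1 benzene-1,2,4-triol (hydroxyquinol); 2 3-methylbut-2-enal (prenal)
Product: 5 2,2-dimethyl-2H-chromene-5,8-dione, via hydroxyquinone 3 (not isolated), via oxatriene 4 (not isolated)
Conditions: PhI(OAc)2 (1.0 equiv), MeCN, 0 °C; then 2 (3 equiv), ethylenediammonium diacetate (10 mol %), 25 °C, 0.05 M
Reagents that add atoms: none
Why: Oxidation of the hydroxyhydroquinone to 3 unmasks a vinylogous acid whose C-3 is the only nucleophilic carbon, so amine-catalysed Knoevenagel condensation with 2 gives oxatriene 4, and oxa-6π electrocyclisation through the carbonyl oxygen next to C-1 gives the para-quinonoid 2H-pyran (ring F), the domino Knoevenagel/electrocyclisation that 2-hydroxy-1,4-naphthoquinone undergoes with enals.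

Step 2
Reactants: 6 1-(2,4,6-trihydroxyphenyl)ethanone (phloroacetophenone); 7 2-methylbuta-1,3-diene (isoprene)
Product: 9 1-(5,7-dihydroxy-2,2-dimethyl-3,4-dihydro-2H-chromen-6-yl)ethanone, via C-prenyl ketone 8 (not isolated)
Conditions: 7 (1.1 equiv), 85% H3PO4, xylene, 30 °C
Reagents that add atoms: none
Why: Acid-mediated Friedel–Crafts C-prenylation by the dimethylallyl cation from isoprene (the two free ring carbons of 6 are equivalent) followed by Markovnikov hydroalkoxylation of the prenyl olefin closes ring E as a 2,2-dimethylchroman, mainly through the para hydroxyl that is not tied to the acetyl group; no stereocentre is formed.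

Step 3
Reactants: 9 1-(5,7-dihydroxy-2,2-dimethyl-3,4-dihydro-2H-chromen-6-yl)ethanone
Product: 10 1-[5-hydroxy-7-(methoxymethoxy)-2,2-dimethyl-3,4-dihydro-2H-chromen-6-yl]ethanone
Conditions: MOMCl (1.05 equiv), K2CO3, acetone, 0 → 25 °C
Reagents that add atoms: chloromethyl methyl ether (MOMCl), COCCl
Why: Williamson-type O-alkylation with one equivalent of MOMCl takes the unhindered 7-OH, because the 5-OH is flanked by the C-4 methylene and is the hydroxyl held in the hydrogen bond to the acetyl oxygen (the pattern of the natural 5-hydroxy-7-alkoxy-6-acylchromans), which leaves only the hydroxyl next to ring E free to close ring C later.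

Step 4
Reactants: 10 1-[5-hydroxy-7-(methoxymethoxy)-2,2-dimethyl-3,4-dihydro-2H-chromen-6-yl]ethanone
Product: 11 (2E)-3-(dimethylamino)-1-[5-hydroxy-7-(methoxymethoxy)-2,2-dimethyl-3,4-dihydro-2H-chromen-6-yl]prop-2-en-1-one
Conditions: DMF-DMA (3 equiv), toluene, 90 °C
Reagents that add atoms: N,N-dimethylformamide dimethyl acetal (DMF-DMA), COC(OC)N(C)C
Why: Condensation of the methyl ketone with DMF-DMA (enaminone formation) is routine for 2-hydroxy-6-(methoxymethoxy)acetophenones, leaves the hydrogen-bonded 5-OH untouched and gives the E enaminone.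

Step 5
Reactants: 11 (2E)-3-(dimethylamino)-1-[5-hydroxy-7-(methoxymethoxy)-2,2-dimethyl-3,4-dihydro-2H-chromen-6-yl]prop-2-en-1-one; 5 2,2-dimethyl-2H-chromene-5,8-dione (2.2 equiv)
Product: 15 Formosanatin D, via hydroquinone isoflavone 12 (not isolated), via quinone isoflavone 13 (not isolated), via MOM ether 14 (not isolated)
Conditions: 5 (2.2 equiv), AcOH–MeCN (1:4), 25 °C then 60 °C; then 1 M HCl, MeOH, 25 °C
Reagents that add atoms: none
Why: Proposed new method: the enaminone α-carbon adds (Michael, Nenitzescu-type) to C-6 of quinone 5, the carbon β to the C-8 carbonyl that is not deactivated as a vinylogous ester (the site at which 2-alkoxybenzoquinones accept enamines), and the only free ortho hydroxyl then closes ring C by addition–elimination with loss of Me2NH to give 12; a second equivalent of 5 oxidises 12 to quinone 13 by hydroquinone–quinone redox exchange, protonation of the distal quinone carbonyl of 13 makes C-2 an oxocarbenium carbon that is captured by the proximal quinone oxygen, and loss of H-2 re-aromatises ring B to the 5-hydroxybenzofuran 14 (ring D), after which HCl/MeOH cleaves the peri MOM acetal; the closest known reaction types are the Nenitzescu synthesis of 5-hydroxybenzofurans from tertiary enaminones and benzoquinones, in which the quinone is also the oxidant, and the domino C–H functionalisation/chromone annulation of ortho-hydroxyaryl enaminones, and no stereocentre is formed.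

**Compound list**

1 | benzene-1,2,4-triol (hydroxyquinol) | Oc1ccc(O)c(O)c1 | starting material
2 | 3-methylbut-2-enal (prenal) | CC(C)=CC=O | starting material
3 | 2-hydroxycyclohexa-2,5-diene-1,4-dione (2-hydroxy-1,4-benzoquinone) | O=C1C=CC(=O)C(O)=C1 | intermediate
4 | (3Z)-3-(3-methylbut-2-en-1-ylidene)cyclohex-5-ene-1,2,4-trione | O=C1C=CC(=O)/C(=C/C=C(C)C)C1=O | intermediate
5 | 2,2-dimethyl-2H-chromene-5,8-dione | CC1(C)C=CC2=C(O1)C(=O)C=CC2=O | intermediate
6 | 1-(2,4,6-trihydroxyphenyl)ethanone (phloroacetophenone) | CC(=O)c1c(O)cc(O)cc1O | starting material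
7 | 2-methylbuta-1,3-diene (isoprene) | C=CC(C)=C | starting material
8 | 1-[2,4,6-trihydroxy-3-(3-methylbut-2-en-1-yl)phenyl]ethanone | CC(=O)c1c(O)cc(O)c(CC=C(C)C)c1O | intermediate
9 | 1-(5,7-dihydroxy-2,2-dimethyl-3,4-dihydro-2H-chromen-6-yl)ethanone | CC(=O)c1c(O)cc2OC(C)(C)CCc2c1O | intermediate
10 | 1-[5-hydroxy-7-(methoxymethoxy)-2,2-dimethyl-3,4-dihydro-2H-chromen-6-yl]ethanone | CC(=O)c1c(OCOC)cc2OC(C)(C)CCc2c1O | intermediate
11 | (2E)-3-(dimethylamino)-1-[5-hydroxy-7-(methoxymethoxy)-2,2-dimethyl-3,4-dihydro-2H-chromen-6-yl]prop-2-en-1-one | CN(C)/C=C/C(=O)c1c(OCOC)cc2OC(C)(C)CCc2c1O | intermediate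
12 | 3-(5,8-dihydroxy-2,2-dimethyl-2H-chromen-6-yl)-5-(methoxymethoxy)-8,8-dimethyl-9,10-dihydro-4H,8H-pyrano[2,3-f]chromen-4-one | COCOc1cc2OC(C)(C)CCc2c2occ(-c3cc(O)c4OC(C)(C)C=Cc4c3O)c(=O)c12 | intermediate
13 | 6-[5-(methoxymethoxy)-8,8-dimethyl-4-oxo-9,10-dihydro-4H,8H-pyrano[2,3-f]chromen-3-yl]-2,2-dimethyl-2H-chromene-5,8-dione | COCOc1cc2OC(C)(C)CCc2c2occ(C3=CC(=O)C4=C(C=CC(C)(C)O4)C3=O)c(=O)c12 | intermediate
14 | 5-O-(methoxymethyl)formosanatin D | CC1(C)C=Cc2c(c(O)cc3c2oc2oc4c5c(cc(OCOC)c4c(=O)c23)OC(C)(C)CC5)O1 | intermediate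
15 | Formosanatin D (coumaronochromone with 5-OH and 5′-OH; 2,2-dimethyl-3,4-dihydro-2H-pyran fused at C-7/C-8 through O-7; 2,2-dimethyl-2H-pyran fused at C-3′/C-4′ through O-4′; achiral) | CC1(C)C=Cc2c(c(O)cc3c2oc2oc4c5c(cc(O)c4c(=O)c23)OC(C)(C)CC5)O1 | target

**Step count and risk**

Total step count: 5. Longest linear sequence: 4 steps (6 → 9 → 10 → 11 → 15); step 1 is a one-step side branch to 5.

The three steps most likely to fail:

Step 5 (highest risk). The cascade is untested. The quinone could take the enaminone at C-7 instead of C-6, the material could stall in the normal Nenitzescu mode as a 3-aroyl-5-hydroxybenzofuran, or excess quinone could damage the product. The fallback sets out from 11 and 5 and comes back at 13; it makes the C-3–C-1′ bond by cross-coupling instead of quinone addition. Iodine in CHCl3 cyclises 11 to 3-iodo-5-(methoxymethoxy)-8,8-dimethyl-9,10-dihydro-4H,8H-pyrano[2,3-f]chromen-4-one F1. Quinone 5 is reduced and methylated (Na2S2O4; Me2SO4, K2CO3) to 5,8-dimethoxy-2,2-dimethyl-2H-chromene F2, brominated para to the ring oxygen (NBS, MeCN) to 6-bromo-5,8-dimethoxy-2,2-dimethyl-2H-chromene F3, and borylated (B2pin2, Pd(dppf)Cl2, KOAc, dioxane) to 2-(5,8-dimethoxy-2,2-dimethyl-2H-chromen-6-yl)-4,4,5,5-tetramethyl-1,3,2-dioxaborolane F4. Suzuki coupling of F1 with F4 (Pd(PPh3)4, K2CO3, aqueous DME) gives 3-(5,8-dimethoxy-2,2-dimethyl-2H-chromen-6-yl)-5-(methoxymethoxy)-8,8-dimethyl-9,10-dihydro-4H,8H-pyrano[2,3-f]chromen-4-one F5. (NH4)2Ce(NO3)6 in aqueous MeCN then oxidatively demethylates the para-dimethoxy ring to quinone 13, which needs only the acid stage of step 5 to reach 15.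

Step 1. Hydroxyquinone 3 is prone to self-condensation before it meets prenal, and some ortho-quinonoid pyran isomer may form. The fallback sets out from 2 and comes back at 5; it builds the pyran on a stable 1,3-dione and reaches the quinone oxidation state last. Prenal 2 and commercial cyclohexane-1,3-dione (ethylenediammonium diacetate, MeOH) give, by the same Knoevenagel/oxa-6π sequence, 2,2-dimethyl-2,6,7,8-tetrahydro-5H-chromen-5-one F6. DDQ in refluxing dioxane aromatises it to 2,2-dimethyl-2H-chromen-5-ol F7. ON(SO3K)2 (Teuber oxidation, KH2PO4 buffer) then oxidises the free para position to give 5.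

Step 2. The prenyl group can also close onto an ortho hydroxyl, giving the 8-acetyl chroman isomer, and a second prenylation can occur; both cost yield and require separation. The fallback sets out from 6 and comes back at 9; it closes ring E by a propargyl Claisen route in which the ring oxygen is the para oxygen by construction. 6 is alkylated at its most acidic para hydroxyl with 3-chloro-3-methylbut-1-yne (K2CO3, KI, CuI, acetone) to 1-[2,6-dihydroxy-4-(2-methylbut-3-yn-2-yloxy)phenyl]ethanone F8. Heating in xylene (140 °C) gives, by Claisen rearrangement, 1,5-H shift and oxa-6π closure onto either of the two equivalent ring carbons, 1-(5,7-dihydroxy-2,2-dimethyl-2H-chromen-6-yl)ethanone F9. H2 over 10% Pd/C in EtOAc saturates the pyran double bond and gives 9.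

**Further compounds**

F1 | step 5 | 3-iodo-5-(methoxymethoxy)-8,8-dimethyl-9,10-dihydro-4H,8H-pyrano[2,3-f]chromen-4-one | COCOc1cc2OC(C)(C)CCc2c2occ(I)c(=O)c12
F2 | step 5 | 5,8-dimethoxy-2,2-dimethyl-2H-chromene | COc1ccc(OC)c2OC(C)(C)C=Cc12
F3 | step 5 | 6-bromo-5,8-dimethoxy-2,2-dimethyl-2H-chromene | COc1c(Br)cc(OC)c2OC(C)(C)C=Cc12
F4 | step 5 | 2-(5,8-dimethoxy-2,2-dimethyl-2H-chromen-6-yl)-4,4,5,5-tetramethyl-1,3,2-dioxaborolane | COc1c(B3OC(C)(C)C(C)(C)O3)cc(OC)c2OC(C)(C)C=Cc12
F5 | step 5 | 3-(5,8-dimethoxy-2,2-dimethyl-2H-chromen-6-yl)-5-(methoxymethoxy)-8,8-dimethyl-9,10-dihydro-4H,8H-pyrano[2,3-f]chromen-4-one | COCOc1cc2OC(C)(C)CCc2c2occ(-c3cc(OC)c4OC(C)(C)C=Cc4c3OC)c(=O)c12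
F6 | step 1 | 2,2-dimethyl-2,6,7,8-tetrahydro-5H-chromen-5-one | CC1(C)C=CC2=C(O1)CCCC2=O
F7 | step 1 | 2,2-dimethyl-2H-chromen-5-ol | CC1(C)C=Cc2c(O)cccc2O1
F8 | step 2 | 1-[2,6-dihydroxy-4-(2-methylbut-3-yn-2-yloxy)phenyl]ethanone | CC(=O)c1c(O)cc(OC(C)(C)C#C)cc1O
F9 | step 2 | 1-(5,7-dihydroxy-2,2-dimethyl-2H-chromen-6-yl)ethanone | CC(=O)c1c(O)cc2OC(C)(C)C=Cc2c1O
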